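**Retrosynthetic overview**

1. Target ⇐ site- and face-selective epoxidation of C1=C10 in a ten-membered triene lactone; the oxirane is formed last.
2. Ten-membered ring ⇐ C3–C4 bond by an intramolecular Nozaki–Hiyama–Kishi reaction of a (Z)-alkenyl iodide with a C3 aldehyde; this sets C3 and keeps the 4Z alkene.
3. C7–C8 bond ⇐ zinc Barbier allylation of a C8 aldehyde with an enantiopure 3-(bromomethyl)butenolide; C6 relays to C7 and C8 and the 6,12-lactone with its exocyclic methylene is delivered directly. The butenolide is made first, from acrolein and propyne, by ring-closing metathesis.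
4. C8–C9–C10(C14)=C1–C2–C3 ⇐ 3-methylanisole: Birch reduction destroys the arene and enol-ether-selective ozonolysis unzips the ring. The ring fixes the Z geometry (hence the cis oxirane) and gives two different carbonyl ends.
5. Ring order: butenolide → ten-membered carbocycle → oxirane. Stereo relay: C6 → C7/C8 → C3 → C1/C10.

Assumption: positions are called C1–C15 by germacrane numbering; read from the SMILES the target is 1R,3S,6S,7S,8R,10S with a 4Z alkene and an oxirane whose two ring bonds are cis (so it derives from a Z alkene).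
Assumption: (S,S)-ProPhenol is taken as the ligand hand that adds the alkynylzinc to the Si face of acrolein; if the sense is the reverse, its mirror image is used with no other change.

**Route**

Step 1
Reactants: 1 3-methylanisole
Product: 2 1-methoxy-5-methylcyclohexa-1,4-diene
Conditions: Li, NH3(l), THF, t-BuOH, −78 → −33 °C; NH4Cl
Reagents that add atoms: none
Why: Birch reduction breaks the aromatic ring and leaves both donor groups on sp2 carbons, so the future C10(C14)=C1 alkene is born inside a six-membered ring with its two CH2 neighbours (C9, C2) necessarily cis.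

Step 2
Reactants: 2 1-methoxy-5-methylcyclohexa-1,4-diene
Product: 5 methyl (3Z)-6,6-dimethoxy-3-methylhex-3-enoate, via hydroperoxy hemiacetal 3 (not isolated), via aldehyde ester 4 (not isolated)
Conditions: O3 (1.0 equiv), CH2Cl2/MeOH 4:1, −78 °C; Me2S, −78 °C → rt; then HC(OMe)3, PPTS (cat.), rt
Reagents that add atoms: ozone, [O-][O+]=O; trimethyl orthoformate, COC(OC)OC
Why: Criegee ozonolysis cuts only the far more electron-rich enol ether alkene, so the methoxy carbon becomes the C8 methyl ester and the other carbon (carbonyl oxide trapped by methanol, then reduced) becomes the C3 aldehyde, which is acetalised at once to stop β,γ → α,β isomerisation; the Z alkene is untouched.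

Step 3
Reactants: 5 methyl (3Z)-6,6-dimethoxy-3-methylhex-3-enoate
Product: 6 (3Z)-6,6-dimethoxy-3-methylhex-3-enal
Conditions: i-Bu2AlH (1.05 equiv), CH2Cl2, −78 °C; aq. potassium sodium tartrate work-up
Reagents that add atoms: none
Why: Partial ester reduction stops at the aldehyde because the tetrahedral aluminium hemiacetal is stable at −78 °C; the acetal and the alkene are inert, and the β,γ-unsaturated aldehyde is used crude.

Step 4
Reactants: 7 acrolein; 8 propyne
Product: 10 (3R)-hex-1-en-4-yn-3-ol, via methyl(prop-1-ynyl)zinc 9 (not isolated)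
Conditions: 8 (3 equiv), Me2Zn (3 equiv), (S,S)-ProPhenol (10 mol %), Ph3P=O (20 mol %), toluene, 0 °C; then 7, 0 °C
Reagents that add atoms: none
Why: Zinc–ProPhenol catalysed enantioselective alkynylation of a non-enolisable enal; the alkynyl group is delivered to the Si face of the aldehyde to give the R carbinol, which becomes C6, the only stereocentre set by a chiral reagent.

Step 5
Reactants: 10 (3R)-hex-1-en-4-yn-3-ol
Product: 12 (3R,4Z)-5-iodohexa-1,4-dien-3-ol, via cyclic sodium alkenylalanate 11 (not isolated)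
Conditions: NaAlH2(OCH2CH2OMe)2, THF, 0 °C → rt; then I2, THF, −78 → 0 °C
Reagents that add atoms: iodine, II
Why: Alkoxide-directed trans-hydroalumination of the propargylic alcohol places aluminium on the distal carbon in a five-membered alanate, and iodinolysis with retention gives the alkenyl iodide with iodine cis to the carbinol carbon (the future 4Z geometry); the vinyl group and the stereocentre are not touched.

Step 6
Reactants: 12 (3R,4Z)-5-iodohexa-1,4-dien-3-ol; 13 2-(bromomethyl)prop-2-enoic acid
Product: 14 (3R,4Z)-5-iodohexa-1,4-dien-3-yl 2-(bromomethyl)prop-2-enoate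
Conditions: DCC, DMAP (5 mol %), CH2Cl2, 0 °C
Reagents that add atoms: none
Why: Steglich esterification of the secondary alcohol under neutral conditions at 0 °C, which leaves the allylic bromide and the stereocentre intact.

Step 7
Reactants: 14 (3R,4Z)-5-iodohexa-1,4-dien-3-yl 2-(bromomethyl)prop-2-enoate
Product: 15 (5R)-3-(bromomethyl)-5-[(1Z)-2-iodoprop-1-en-1-yl]furan-2(5H)-one
Conditions: second-generation Grubbs catalyst (5 mol %), CH2Cl2 (0.01 M), 40 °C
Reagents that add atoms: none
Why: Ring-closing metathesis: the ruthenium carbene loads on the vinyl group and closes onto the 1,1-disubstituted acrylate to give the butenolide (C7=C11), while the trisubstituted iodoalkene is inert and C6 is unaffected.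

Step 8
Reactants: 6 (3Z)-6,6-dimethoxy-3-methylhex-3-enal; 15 (5R)-3-(bromomethyl)-5-[(1Z)-2-iodoprop-1-en-1-yl]furan-2(5H)-one
Product: 17 (4S,5R)-4-[(1R,3Z)-1-hydroxy-6,6-dimethoxy-3-methylhex-3-en-1-yl]-5-[(1Z)-2-iodoprop-1-en-1-yl]-3-methylideneoxolan-2-one, via allylzinc bromide 16 (not isolated)
Conditions: Zn dust, THF/sat. aq. NH4Cl 2:1, 0 °C → rt
Reagents that add atoms: none
Why: Barbier allylation: the allylzinc reacts at its γ-carbon C7 through a six-membered Zimmerman–Traxler chair. The ring-locked (E-type) allyl unit and an equatorial aldehyde residue give the C7/C8 relationship of the target (8R). Attack anti to the C6 alkenyl group gives the 6,7-trans lactone (7S). The double bond moves out to the exocyclic methylene, and the alkenyl iodide and acetal survive the near-neutral medium.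

Step 9
Reactants: 17 (4S,5R)-4-[(1R,3Z)-1-hydroxy-6,6-dimethoxy-3-methylhex-3-en-1-yl]-5-[(1Z)-2-iodoprop-1-en-1-yl]-3-methylideneoxolan-2-one
Product: 18 (1R,3Z)-1-[(2R,3S)-2-[(1Z)-2-iodoprop-1-en-1-yl]-4-methylidene-5-oxooxolan-3-yl]-6,6-dimethoxy-3-methylhex-3-en-1-yl 2-methylpropanoate
Conditions: (i-PrCO)2O, DMAP (cat.), pyridine, CH2Cl2, 0 °C
Reagents that add atoms: isobutyric anhydride, CC(C)C(=O)OC(=O)C(C)C
Why: DMAP-catalysed acylation of the C8 hydroxyl is fast at 0 °C and, done directly after step 8, blocks translactonisation to the 8,12-lactone; no stereocentre is touched.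

Step 10
Reactants: 18 (1R,3Z)-1-[(2R,3S)-2-[(1Z)-2-iodoprop-1-en-1-yl]-4-methylidene-5-oxooxolan-3-yl]-6,6-dimethoxy-3-methylhex-3-en-1-yl 2-methylpropanoate
Product: 19 (1R,3Z)-1-[(2R,3S)-2-[(1Z)-2-iodoprop-1-en-1-yl]-4-methylidene-5-oxooxolan-3-yl]-3-methyl-6-oxohex-3-en-1-yl 2-methylpropanoate
Conditions: LiBF4, MeCN/H2O 50:1, rt
Reagents that add atoms: water, O
Why: Mild Lewis-acid-assisted acetal hydrolysis frees the C3 aldehyde without cleaving the ester or lactone and without moving the β,γ-alkene; the aldehyde is used at once.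

Step 11
Reactants: 19 (1R,3Z)-1-[(2R,3S)-2-[(1Z)-2-iodoprop-1-en-1-yl]-4-methylidene-5-oxooxolan-3-yl]-3-methyl-6-oxohex-3-en-1-yl 2-methylpropanoate
Product: 21 (3S,6S,7S,8R)-3-hydroxy-8-(2-methylpropanoyloxy)germacra-1(10)Z,4Z,11(13)-trien-12,6-olide, via alkenylchromium dichloride 20 (not isolated)
Conditions: CrCl2 (10 equiv), NiCl2 (1 wt % of CrCl2), DMSO/THF 3:1, rt, syringe-pump addition to 0.002 M
Reagents that add atoms: none
Why: Nozaki–Hiyama–Kishi macrocyclisation: zerovalent nickel inserts into the C–I bond, the alkenyl group passes to trivalent chromium with retention of the Z geometry and adds only to the aldehyde, with the two Z alkenes acting as turn elements; C3 is set under macrocyclic control and the 3S alcohol (hydroxyl on the face of O6 and O8) is the planned but unproven outcome, and the low NiCl2 loading suppresses nickel-mediated closure onto the methylene lactone.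

Step 12
Reactants: 21 (3S,6S,7S,8R)-3-hydroxy-8-(2-methylpropanoyloxy)germacra-1(10)Z,4Z,11(13)-trien-12,6-olide
Product: 22 (1R,3S,6S,7S,8R,10S)-1,10-epoxy-3-hydroxy-8-(2-methylpropanoyloxy)germacra-4Z,11(13)-dien-12,6-olide (CNP0261225.1)
Conditions: mCPBA (1.05 equiv), NaHCO3, CH2Cl2, −20 → 0 °C
Reagents that add atoms: meta-chloroperbenzoic acid, OOC(=O)c1cccc(Cl)c1
Why: Prilezhaev epoxidation: C1=C10 is the only electron-rich alkene (C4=C5 has two allylic C–O bonds, C11=C13 is conjugated to the lactone), and hydrogen bonding to the homoallylic C3 hydroxyl (Henbest-type delivery) should guide the peracid to the face carrying O3, O6 and O8 to give the 1R,10S oxirane; the face selectivity is the planned but unproven outcome, and the cis ring bonds follow from the Z alkene fixed in step 1.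

**Compound list**

1 | 3-methylanisole (1-methoxy-3-methylbenzene) | COc1cccc(C)c1 | starting material
2 | 1-methoxy-5-methylcyclohexa-1,4-diene | COC1=CCC=C(C)C1 | intermediate
3 | methyl (3Z)-6-hydroperoxy-6-methoxy-3-methylhex-3-enoate (racemic at C6) | COC(=O)C/C(C)=C\CC(OC)OO | intermediate
4 | methyl (3Z)-3-methyl-6-oxohex-3-enoate | COC(=O)C/C(C)=C\CC=O | intermediate
5 | methyl (3Z)-6,6-dimethoxy-3-methylhex-3-enoate | COC(=O)C/C(C)=C\CC(OC)OC | intermediate
6 | (3Z)-6,6-dimethoxy-3-methylhex-3-enal | O=CC/C(C)=C\CC(OC)OC | intermediate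
7 | acrolein (prop-2-enal) | C=CC=O | starting material
8 | propyne | CC#C | starting material
9 | methyl(prop-1-ynyl)zinc | CC#C[Zn]C | intermediate
10 | (3R)-hex-1-en-4-yn-3-ol | C=C[C@@H](O)C#CC | intermediate
11 | sodium (5R)-2,2-bis(2-methoxyethoxy)-3-methyl-5-vinyl-2,5-dihydro-1,2-oxaluminol-2-uide (cyclic alkenylalanate) | C=C[C@@H]1C=C(C)[Al-](OCCOC)(OCCOC)O1.[Na+] | intermediate
12 | (3R,4Z)-5-iodohexa-1,4-dien-3-ol | C=C[C@@H](O)/C=C(/C)I | intermediate
13 | 2-(bromomethyl)prop-2-enoic acid | C=C(CBr)C(=O)O | starting material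
14 | (3R,4Z)-5-iodohexa-1,4-dien-3-yl 2-(bromomethyl)prop-2-enoate | C=C[C@@H](OC(=O)C(=C)CBr)/C=C(/C)I | intermediate
15 | (5R)-3-(bromomethyl)-5-[(1Z)-2-iodoprop-1-en-1-yl]furan-2(5H)-one | O=C1O[C@@H](/C=C(/C)I)C=C1CBr | intermediate
16 | bromo{[(5R)-5-[(1Z)-2-iodoprop-1-en-1-yl]-2-oxo-2,5-dihydrofuran-3-yl]methyl}zinc | Br[Zn]CC1=C[C@H](/C=C(/C)I)OC1=O | intermediate
17 | (4S,5R)-4-[(1R,3Z)-1-hydroxy-6,6-dimethoxy-3-methylhex-3-en-1-yl]-5-[(1Z)-2-iodoprop-1-en-1-yl]-3-methylideneoxolan-2-one | C=C1C(=O)O[C@@H](/C=C(/C)I)[C@@H]1[C@H](O)C/C(C)=C\CC(OC)OC | intermediate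
18 | (1R,3Z)-1-[(2R,3S)-2-[(1Z)-2-iodoprop-1-en-1-yl]-4-methylidene-5-oxooxolan-3-yl]-6,6-dimethoxy-3-methylhex-3-en-1-yl 2-methylpropanoate | C=C1C(=O)O[C@@H](/C=C(/C)I)[C@@H]1[C@H](OC(=O)C(C)C)C/C(C)=C\CC(OC)OC | intermediate
19 | (1R,3Z)-1-[(2R,3S)-2-[(1Z)-2-iodoprop-1-en-1-yl]-4-methylidene-5-oxooxolan-3-yl]-3-methyl-6-oxohex-3-en-1-yl 2-methylpropanoate | C=C1C(=O)O[C@@H](/C=C(/C)I)[C@@H]1[C@H](OC(=O)C(C)C)C/C(C)=C\CC=O | intermediate
20 | dichloro[(Z)-alkenyl]chromium derived from 19 (trivalent chromium in place of iodine at C4) | C=C1C(=O)O[C@@H](/C=C(/C)[Cr](Cl)Cl)[C@@H]1[C@H](OC(=O)C(C)C)C/C(C)=C\CC=O | intermediate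
21 | (3S,6S,7S,8R)-3-hydroxy-8-(2-methylpropanoyloxy)germacra-1(10)Z,4Z,11(13)-trien-12,6-olide | C=C1C(=O)O[C@H]2/C=C(/C)[C@@H](O)C/C=C(/C)C[C@@H](OC(=O)C(C)C)[C@H]12 | intermediate
22 | (1R,3S,6S,7S,8R,10S)-1,10-epoxy-3-hydroxy-8-(2-methylpropanoyloxy)germacra-4Z,11(13)-dien-12,6-olide | C=C1C(=O)O[C@H]2/C=C(/C)[C@@H](O)C[C@H]3O[C@@]3(C)C[C@@H](OC(=O)C(C)C)[C@H]12 | target

**Count**

Total steps: 12. Longest linear sequence: 9 (steps 4–12, from acrolein); the arene branch is 8 (steps 1–3, 8–12).

**Steps most likely to fail**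

Step 11 is the weakest point. A ten-membered ring is closed and C3 is set only by the conformation of the ring, so the wrong epimer or a poor ratio is the likely failure. The fallback sets out from 19 and moves the stereocontrol to a reagent. The same CrCl2/NiCl2 closure is run and the (3R)-epimer of 21, (3R,6S,7S,8R)-3-hydroxy-8-(2-methylpropanoyloxy)germacra-1(10)Z,4Z,11(13)-trien-12,6-olide F1 (alone or mixed with 21), is oxidised with Dess–Martin periodinane (NaHCO3, CH2Cl2, 0 °C) to the ten-membered Z-enone, (6S,7S,8R)-8-(2-methylpropanoyloxy)-3-oxogermacra-1(10)Z,4Z,11(13)-trien-12,6-olide F2. Reduction with (R)-2-methyl-CBS-oxazaborolidine and catecholborane (toluene, −78 °C), with the α-branched alkenyl group as the large substituent, gives the 3S alcohol, and the route is rejoined at 21.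

Step 12 may deliver the oxygen to the wrong face of C1=C10, since the face preference of a Z alkene in this ring is not secure. The fallback sets out from 21 and inverts the facial outcome by a halohydrin route. NBS in THF/H2O (0 °C) puts bromine on the face the peracid prefers and water on C10 from the other face, giving the bromohydrin (1S,3S,6S,7S,8R,10S)-1-bromo-3,10-dihydroxy-8-(2-methylpropanoyloxy)germacra-4Z,11(13)-dien-12,6-olide F3. K2CO3 in acetone (rt) then closes the oxirane by SN2 displacement at C1, and the route is rejoined at 22.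

Step 4 may give low enantiomeric excess or polymer, because acrolein is a small and reactive enal.

**Further compounds**

F1 | step 11 | (3R,6S,7S,8R)-3-hydroxy-8-(2-methylpropanoyloxy)germacra-1(10)Z,4Z,11(13)-trien-12,6-olide | C=C1C(=O)O[C@H]2/C=C(/C)[C@H](O)C/C=C(/C)C[C@@H](OC(=O)C(C)C)[C@H]12
F2 | step 11 | (6S,7S,8R)-8-(2-methylpropanoyloxy)-3-oxogermacra-1(10)Z,4Z,11(13)-trien-12,6-olide | C=C1C(=O)O[C@H]2/C=C(/C)C(=O)C/C=C(/C)C[C@@H](OC(=O)C(C)C)[C@H]12
F3 | step 12 | (1S,3S,6S,7S,8R,10S)-1-bromo-3,10-dihydroxy-8-(2-methylpropanoyloxy)germacra-4Z,11(13)-dien-12,6-olide | C=C1C(=O)O[C@H]2/C=C(/C)[C@@H](O)C[C@H](Br)[C@@](C)(O)C[C@@H](OC(=O)C(C)C)[C@H]12
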